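**Plan**

1. Retrosynthetic cuts: first the C1'–CH2 bond of the bridge (the bridge carbon comes from an iminium salt, the pyranone arrives complete); then the C4'–O and C5'–C(=O) bonds together (aryne plus isobutyric acid); then the C3'–prenyl bond (aryllithium plus prenyl bromide). The pyranone is cut to 3-pentanone and malonyl dichloride.
2. Enabling feature: on the benzene ring the C4' hydroxyl and the C5' isobutyryl group are neighbours, flanked by the C3' prenyl group and the C6' methoxy group. This is the footprint of a C4'≡C5' aryne that has inserted into the HO–C(=O) bond of isobutyric acid, with C6'–OMe steering oxygen to C4'.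
3. Forward order: 5-methoxyresorcinol → bis-MOM ether → prenyl at C3' → bromine at C5' → diol → one-pot retro-Brook/triflation (SiMe3 at C5', OTf at C4') → MOM on the C2' oxygen → aryne insertion → MOM removal → three-component union with the pyranone.
4. The pyran-2-one ring is the only ring built. It is made separately and joined last, because it is a diene toward arynes and carries an acidic hydroxyl.
5. Stereochemistry: none to set. The target has no stereocentre and no double bond with E/Z isomerism.

Key step: step 7

Remark: ring carbons of all benzene intermediates carry the primed locants of the target (C1' CH2 bridge, C2' OH, C3' prenyl, C4' OH, C5' isobutyryl, C6' OMe). It is assumed that acylation of the silyl enol ether of 3-pentanone is more reliable than direct reaction of the ketone with malonyl dichloride, so the enol ether is used.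

**Route**

Step 1
Reactants: 1 5-methoxyresorcinol
Product: 2 1-methoxy-3,5-bis(methoxymethoxy)benzene
Conditions: MOMCl (2.5 equiv), i-Pr2NEt, CH2Cl2, 0 °C to rt
Reagents that add atoms: chloromethyl methyl ether (MOMCl), COCCl
Why: Williamson-type O-alkylation of both phenols with a hard electrophile should go cleanly to oxygen, and the two MOM ethers then serve as directing groups for metalation.

Step 2
Reactants: 2 1-methoxy-3,5-bis(methoxymethoxy)benzene; 3 prenyl bromide (1-bromo-3-methylbut-2-ene)
Product: 6 5-methoxy-1,3-bis(methoxymethoxy)-2-(3-methylbut-2-en-1-yl)benzene, via aryllithium 4 (not isolated), via arylcopper 5 (not isolated)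
Conditions: n-BuLi, THF, 0 °C to rt; CuI, −40 °C; 3, −40 °C to rt
Reagents that add atoms: none
Why: Directed ortho-metalation should remove the ring proton between the two OMOM groups (C3'), where both acetal oxygens hold lithium, and transmetalation to copper should give SN2 coupling with prenyl bromide without allylic transposition.

Step 3
Reactants: 6 5-methoxy-1,3-bis(methoxymethoxy)-2-(3-methylbut-2-en-1-yl)benzene
Product: 7 2-bromo-1-methoxy-3,5-bis(methoxymethoxy)-4-(3-methylbut-2-en-1-yl)benzene
Conditions: NBS (1.0 equiv), CH2Cl2, −78 to −20 °C, dark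
Reagents that add atoms: N-bromosuccinimide (NBS), O=C1CCC(=O)N1Br
Why: Electrophilic aromatic bromination should take place on the trialkoxy ring, which is far more nucleophilic than the trisubstituted alkene; no free phenol is present to trap a bromonium ion, and because the two open ring positions are equivalent and the first bromine deactivates the ring, one equivalent should stop at the monobromide (bromine at C5').

Step 4
Reactants: 7 2-bromo-1-methoxy-3,5-bis(methoxymethoxy)-4-(3-methylbut-2-en-1-yl)benzene
Product: 8 4-bromo-5-methoxy-2-(3-methylbut-2-en-1-yl)benzene-1,3-diol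
Conditions: 2 M HCl in MeOH, rt
Reagents that add atoms: none
Why: Acid-catalysed acetal exchange (methanolysis of the MOM ethers) under dilute, cold conditions is a standard way to free ortho-prenyl phenols without closing a chroman.

Step 5
Reactants: 8 4-bromo-5-methoxy-2-(3-methylbut-2-en-1-yl)benzene-1,3-diol
Product: 13 5-hydroxy-3-methoxy-6-(3-methylbut-2-en-1-yl)-2-(trimethylsilyl)phenyl trifluoromethanesulfonate, via bis(trimethylsilyl) ether 9 (not isolated), via aryllithium 10 (not isolated), via lithium phenoxide 11 (not isolated), via silyl ether triflate 12 (not isolated)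
Conditions: (Me3Si)2NH, THF, 65 °C, then evaporation; n-BuLi (1.05 equiv), THF, −78 °C; Tf2O, −78 to 0 °C; aq. NaHCO3, then MeOH, cat. AcOH, rt
Reagents that add atoms: hexamethyldisilazane, C[Si](C)(C)N[Si](C)(C)C; trifluoromethanesulfonic anhydride (Tf2O), O=S(=O)(OS(=O)(=O)C(F)(F)F)C(F)(F)F
Why: This is the standard one-pot route from ortho-bromophenols to ortho-silylaryl triflates: bromine–lithium exchange at C5' triggers a retro-Brook rearrangement (1,3 O→C silyl shift) from the C4' oxygen only, so only that oxygen becomes a phenoxide and is triflated, while the C2' silyl ether stays until it is hydrolysed in the work-up.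

Step 6
Reactants: 13 5-hydroxy-3-methoxy-6-(3-methylbut-2-en-1-yl)-2-(trimethylsilyl)phenyl trifluoromethanesulfonate
Product: 14 3-methoxy-5-(methoxymethoxy)-6-(3-methylbut-2-en-1-yl)-2-(trimethylsilyl)phenyl trifluoromethanesulfonate
Conditions: MOMCl, i-Pr2NEt, CH2Cl2, 0 °C to rt
Reagents that add atoms: chloromethyl methyl ether (MOMCl), COCCl
Why: O-alkylation of the remaining phenol (Williamson-type MOM protection) under amine base, with no fluoride present, should leave the silyl triflate intact and removes the one nucleophile that would compete for the aryne.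

Step 7
Reactants: 14 3-methoxy-5-(methoxymethoxy)-6-(3-methylbut-2-en-1-yl)-2-(trimethylsilyl)phenyl trifluoromethanesulfonate; 15 isobutyric acid
Product: 17 1-[2-hydroxy-6-methoxy-4-(methoxymethoxy)-3-(3-methylbut-2-en-1-yl)phenyl]-2-methylpropan-1-one, via aryne 16 (not isolated)
Conditions: 15 (1.5 equiv), CsF (4 equiv), THF, 125 °C, sealed tube
Reagents that add atoms: none
Why: Fluoride attacks silicon and triflate leaves to give aryne 16 (C4'≡C5'); cesium isobutyrate adds through oxygen to C4', the aryl anion at C5' attacks the ester carbonyl through a four-membered alkoxide, and ring opening gives the C5' ketone and the C4' phenoxide, so the aryne has inserted into the C(acyl)–O bond. The closest known reaction type is the CsF-induced insertion of arynes into the carbon–oxygen bond of carboxylic acids in hot THF to give ortho-hydroxyaryl ketones, which with 3-methoxybenzyne places the acyl group next to the methoxy group. No ring is closed and no stereocentre is formed. The regioselectivity needed (oxygen to C4', carbon to C5') should be secured by the C6' methoxy group, whose inductive effect distorts the aryne so that the nucleophile adds to the remote carbon and the charge builds up beside the C–O bond; this bias is expected to outweigh the steric effect of the C3' prenyl group. The acyl shift must outrun protonation of the aryl anion, which would give only the aryl ester, hence THF at 125 °C with sparingly soluble cesium salts as the proton source. Chemoselectivity comes from the substrate: the C2' oxygen is a MOM ether so no phenoxide competes, no diene such as the pyranone is present yet, and the absence of any Lewis acid leaves the prenyl group beside the new phenol uncyclised.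

Step 8
Reactants: 17 1-[2-hydroxy-6-methoxy-4-(methoxymethoxy)-3-(3-methylbut-2-en-1-yl)phenyl]-2-methylpropan-1-one
Product: 18 1-[2,4-dihydroxy-6-methoxy-3-(3-methylbut-2-en-1-yl)phenyl]-2-methylpropan-1-one
Conditions: 2 M HCl in MeOH, rt to 40 °C
Reagents that add atoms: none
Why: Acid-catalysed methanolysis of the MOM ether, which is activated by the para ketone, should proceed under conditions too mild to protonate the prenyl double bond.

Step 9
Reactants: 19 3-pentanone
Product: 20 3-(trimethylsilyloxy)pent-2-ene (E/Z mixture)
Conditions: TMSOTf, Et3N, CH2Cl2, 0 °C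
Reagents that add atoms: trimethylsilyl trifluoromethanesulfonate (TMSOTf), C[Si](C)(C)OS(=O)(=O)C(F)(F)F
Why: Soft enolisation and O-silylation of a symmetrical ketone gives a single constitutional silyl enol ether, whose double-bond geometry is lost in the next step.

Step 10
Reactants: 20 3-(trimethylsilyloxy)pent-2-ene; 21 malonyl dichloride
Product: 22 6-ethyl-4-hydroxy-5-methyl-2H-pyran-2-one
Conditions: Et2O, −78 °C to rt; aqueous work-up
Reagents that add atoms: none
Why: C-acylation of the silyl enol ether by one acid chloride followed by O-acylation of the resulting enol by the second (lactonisation to the six-membered ring) is the established silyl enol ether/malonyl dichloride synthesis of 4-hydroxy-2-pyranones and places ethyl at C6 and methyl at C5.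

Step 11
Reactants: 18 1-[2,4-dihydroxy-6-methoxy-3-(3-methylbut-2-en-1-yl)phenyl]-2-methylpropan-1-one; 22 6-ethyl-4-hydroxy-5-methyl-2H-pyran-2-one
Product: 25 6-ethyl-4-hydroxy-3-{[2,4-dihydroxy-6-methoxy-3-(3-methylbut-2-en-1-yl)-5-(2-methylpropanoyl)phenyl]methyl}-5-methyl-2H-pyran-2-one, via pyranone Mannich base 23 (not isolated), via methylidene pyrandione 24 (not isolated)
Conditions: 22, H2C=NMe2+ I− (Eschenmoser's salt, 1.0 equiv), MeCN, rt; then 18, 50 °C
Reagents that add atoms: N,N-dimethylmethyleneiminium iodide (Eschenmoser's salt), C=[N+](C)C.[I-]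
Why: A Mannich reaction at pyranone C3, loss of dimethylamine to the methylidene pyrandione and Friedel–Crafts-type conjugate addition of the only free ring carbon of 18 (C1', ortho to a free hydroxyl) form the methylene bridge, a three-component coupling known for closely related acylphloroglucinol–pyranone pairs.

**Compound list**

1 | 5-methoxyresorcinol (5-methoxybenzene-1,3-diol) | COc1cc(O)cc(O)c1 | starting material
2 | 1-methoxy-3,5-bis(methoxymethoxy)benzene | COCOc1cc(OC)cc(OCOC)c1 | intermediate
3 | prenyl bromide (1-bromo-3-methylbut-2-ene) | CC(C)=CCBr | starting material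
4 | [4-methoxy-2,6-bis(methoxymethoxy)phenyl]lithium | [Li]c1c(OCOC)cc(OC)cc1OCOC | intermediate (not isolated)
5 | [4-methoxy-2,6-bis(methoxymethoxy)phenyl]copper | [Cu]c1c(OCOC)cc(OC)cc1OCOC | intermediate (not isolated)
6 | 5-methoxy-1,3-bis(methoxymethoxy)-2-(3-methylbut-2-en-1-yl)benzene | COCOc1cc(OC)cc(OCOC)c1CC=C(C)C | intermediate
7 | 2-bromo-1-methoxy-3,5-bis(methoxymethoxy)-4-(3-methylbut-2-en-1-yl)benzene | COCOc1cc(OC)c(Br)c(OCOC)c1CC=C(C)C | intermediate
8 | 4-bromo-5-methoxy-2-(3-methylbut-2-en-1-yl)benzene-1,3-diol | COc1cc(O)c(CC=C(C)C)c(O)c1Br | intermediate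
9 | [4-bromo-5-methoxy-2-(3-methylbut-2-en-1-yl)-1,3-phenylene]bis(oxy)bis(trimethylsilane) | COc1cc(O[Si](C)(C)C)c(CC=C(C)C)c(O[Si](C)(C)C)c1Br | intermediate (not isolated)
10 | [6-methoxy-3-(3-methylbut-2-en-1-yl)-2,4-bis(trimethylsilyloxy)phenyl]lithium | COc1cc(O[Si](C)(C)C)c(CC=C(C)C)c(O[Si](C)(C)C)c1[Li] | intermediate (not isolated)
11 | lithium 3-methoxy-6-(3-methylbut-2-en-1-yl)-2-(trimethylsilyl)-5-(trimethylsilyloxy)phenolate | [Li+].[O-]c1c(CC=C(C)C)c(O[Si](C)(C)C)cc(OC)c1[Si](C)(C)C | intermediate (not isolated)
12 | 3-methoxy-6-(3-methylbut-2-en-1-yl)-2-(trimethylsilyl)-5-(trimethylsilyloxy)phenyl trifluoromethanesulfonate | COc1cc(O[Si](C)(C)C)c(CC=C(C)C)c(OS(=O)(=O)C(F)(F)F)c1[Si](C)(C)C | intermediate (not isolated)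
13 | 5-hydroxy-3-methoxy-6-(3-methylbut-2-en-1-yl)-2-(trimethylsilyl)phenyl trifluoromethanesulfonate | COc1cc(O)c(CC=C(C)C)c(OS(=O)(=O)C(F)(F)F)c1[Si](C)(C)C | intermediate
14 | 3-methoxy-5-(methoxymethoxy)-6-(3-methylbut-2-en-1-yl)-2-(trimethylsilyl)phenyl trifluoromethanesulfonate | COCOc1cc(OC)c([Si](C)(C)C)c(OS(=O)(=O)C(F)(F)F)c1CC=C(C)C | intermediate
15 | isobutyric acid (2-methylpropanoic acid) | CC(C)C(=O)O | starting material
16 | 3-methoxy-5-(methoxymethoxy)-6-(3-methylbut-2-en-1-yl)benzyne (C4'≡C5' aryne) | COCOC1=C(CC=C(C)C)C#CC(OC)=C1 | intermediate (not isolated)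
17 | 1-[2-hydroxy-6-methoxy-4-(methoxymethoxy)-3-(3-methylbut-2-en-1-yl)phenyl]-2-methylpropan-1-one | COCOc1cc(OC)c(C(=O)C(C)C)c(O)c1CC=C(C)C | intermediate
18 | 1-[2,4-dihydroxy-6-methoxy-3-(3-methylbut-2-en-1-yl)phenyl]-2-methylpropan-1-one | COc1cc(O)c(CC=C(C)C)c(O)c1C(=O)C(C)C | intermediate
19 | 3-pentanone | CCC(=O)CC | starting material
20 | 3-(trimethylsilyloxy)pent-2-ene (E/Z mixture) | CC=C(CC)O[Si](C)(C)C | intermediate
21 | malonyl dichloride | O=C(Cl)CC(=O)Cl | starting material
22 | 6-ethyl-4-hydroxy-5-methyl-2H-pyran-2-one | CCc1oc(=O)cc(O)c1C | intermediate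
23 | 3-[(dimethylamino)methyl]-6-ethyl-4-hydroxy-5-methyl-2H-pyran-2-one | CCc1oc(=O)c(CN(C)C)c(O)c1C | intermediate (not isolated)
24 | 6-ethyl-5-methyl-3-methylidene-2H-pyran-2,4(3H)-dione | CCC1=C(C)C(=O)C(=C)C(=O)O1 | intermediate (not isolated)
25 | 6-ethyl-4-hydroxy-3-{[2,4-dihydroxy-6-methoxy-3-(3-methylbut-2-en-1-yl)-5-(2-methylpropanoyl)phenyl]methyl}-5-methyl-2H-pyran-2-one (CNP0149198.0) | CCc1oc(=O)c(Cc2c(O)c(CC=C(C)C)c(O)c(C(=O)C(C)C)c2OC)c(O)c1C | target

**Step count and risks**

Total step count: 11. Longest linear sequence: 9 steps (steps 1–8 and 11); the pyranone branch is steps 9–10.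

Steps most likely to fail:

Step 7. The ortho-acyloxyaryl anion may be protonated before the acyl shift, so that only O-arylation of the acid occurs. Steric pressure from the C3' prenyl group may divert the carboxylate to C5'. The aryne may also be consumed by an ene reaction with the prenyl alkene of a second molecule. The fallback abandons the aryne and sets out from bromide 7. Magnesium insertion (Mg, LiCl, THF, rt to 40 °C) would give the arylmagnesium bromide F1. F1 is acylated with N-methoxy-N,2-dimethylpropanamide (THF, 0 °C to rt) to the bis-MOM ketone 1-[6-methoxy-2,4-bis(methoxymethoxy)-3-(3-methylbut-2-en-1-yl)phenyl]-2-methylpropan-1-one F2. Treatment with 2 M HCl in MeOH then removes both MOM groups, and the route is rejoined at 18.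

Step 11. The methylidene pyrandione may be captured by a second pyranone (methylene-bis-pyranone formation) or by a phenolic oxygen, and C1', flanked by the methoxy group, may add too slowly. The fallback sets out from 18. Ortho-formylation of the free phenol (MgCl2, Et3N, paraformaldehyde, MeCN, reflux) at the only open ring carbon would give 2,4-dihydroxy-6-methoxy-3-(3-methylbut-2-en-1-yl)-5-(2-methylpropanoyl)benzaldehyde F3. A one-pot organocatalytic reductive Knoevenagel alkylation of pyranone 22 with F3 (L-proline cat., Hantzsch ester, CH2Cl2, rt) then fixes the bridge carbon on the arene beforehand and comes back to the route at 25.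

Step 3. Electrophilic bromine may attack the prenyl double bond, with a neighbouring MOM oxygen closing a bromochroman, or a second ring bromination may occur. The fallback sets out from 6. Directed ortho-metalation (n-BuLi, TMEDA, THF, 0 °C) at the ring carbon between OMOM and OMe would give [6-methoxy-2,4-bis(methoxymethoxy)-3-(3-methylbut-2-en-1-yl)phenyl]lithium F4. Quenching at −78 °C with 1,2-dibromotetrachloroethane introduces bromine without any free electrophilic halogen, and the route is rejoined at 7.

Further compounds
F1 | step 7 | bromo[6-methoxy-2,4-bis(methoxymethoxy)-3-(3-methylbut-2-en-1-yl)phenyl]magnesium | Br[Mg]c1c(OC)cc(OCOC)c(CC=C(C)C)c1OCOC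
F2 | step 7 | 1-[6-methoxy-2,4-bis(methoxymethoxy)-3-(3-methylbut-2-en-1-yl)phenyl]-2-methylpropan-1-one | COCOc1cc(OC)c(C(=O)C(C)C)c(OCOC)c1CC=C(C)C
F3 | step 11 | 2,4-dihydroxy-6-methoxy-3-(3-methylbut-2-en-1-yl)-5-(2-methylpropanoyl)benzaldehyde | O=Cc1c(O)c(CC=C(C)C)c(O)c(C(=O)C(C)C)c1OC
F4 | step 3 | [6-methoxy-2,4-bis(methoxymethoxy)-3-(3-methylbut-2-en-1-yl)phenyl]lithium | [Li]c1c(OC)cc(OCOC)c(CC=C(C)C)c1OCOC
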